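The readings are calculated with made-up constants; scatter was added.

The flasks are read at 12 h, and the question is how much of the links stands then.

| setting | Tuesday's | Friday's | ochre | amber | red | violet | grey |
|---|---|---|---|---|---|---|---|
| first end groups | 0.0040 M | 0.0040 M | 0.0040 M | 0.012 M | 0.040 M | 0.12 M | 0.40 M |
| second end groups | 0.118 M | 0.059 M | 0.118 M | 0.118 M | 0.118 M | 0.118 M | 0.118 M |
| one-sided end groups | 0.0080 M | 0.012 M | 0.0120 M | 0.0120 M | 0.0120 M | 0.0120 M | 0.0120 M |
| remark | run made earlier | run made earlier |  |  |  |  |  |
| time |  |  | 12 h | 12 h | 12 h | 12 h | 12 h |

- Tuesday's (time / h: links / %, first end groups / %): 0.333: 11.7, 80.7; 0.667: 16.9, 65.5; 1.00: 22.1, 49.6; 1.33: 27.6, 40.4; 1.50: 26.9, 37.0; 2.00: 29.2, 25.6; 2.50: 32.1, 19.3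
- Friday's (time / h: links / %, first end groups / %): 0.133: 3.2, 91.4; 0.333: 3.8, 80.0; 0.667: 8.0, 65.4; 1.00: 10.8, 53.4; 1.33: 13.4, 44.2; 2.00: 15.5, 27.9; 2.50: 15.3, 22.1

(readings scatter by 1 percentage point)

- what may be going on: first end groups + second end groups -> links; first end groups + one-sided end groups -> capped ends; links -> over-reaction product
- "hardly changes" means that all values lie within two and a half points (for a concentration: within two and a half percent of the largest)

- [links] at the end for ochre, amber, red, violet, grey, in this order
- how the row runs (falls all the way / hardly changes / rises all the way / rises, then falls / falls, then rises)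

*What can be read early in the runs?* Of the first end groups used up over the first 1.00 h, links hold 48.7% on Tuesday and 22.3% on Friday.

*What do you make of that?* I take the rest as capped ends and divide out the concentrations. This gives 15.6 from Tuesday, about the same as 17.1 from Friday. So I carry their mean, S = 16.3, as a reading of how many times more readily a first end group takes a one-sided end group than a second end group at equal concentration. It leans high, since the rest I counted as capped ends also holds whatever links have gone on to over-reaction product. What it tries to read is a selectivity factor.

*And in ochre?* I freeze both partners at their charges. Capping then beats linking by 1.66 to one, so capped ends take 62.4% of the charge.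

*Is freezing fair?* Roughly, since that capping uses 20.8% of the one-sided end groups in ochre, so my share leans high. Both steps use the same first end groups, so under these two steps the fraction left of the one-sided end groups is the fraction left of the second end groups raised to the power S.

*And further along the row?* In violet the one-sided end groups can cap at most 10.0% of the charge, far less than 62.4%, so the share open to links grows. In grey the charge of 0.40 M is more than the 0.130 M of both partners together, so the partners are the limiting reagent. I commit to a rise and then a fall, without a reckoning of how many links survive.

The forecast gives 2.300 × 10⁻⁴ M, 7.800 × 10⁻⁴ M, 0.005 M, 0.018 M and 0.0135 M, a row that rises, then falls, and says “the peak comes near equal charges”.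

    first end groups + second end groups → links (k = 3.10 M⁻¹ h⁻¹)
    first end groups + one-sided end groups → capped ends (k = 41.0 M⁻¹ h⁻¹)
    links → over-reaction product (k = 0.230 h⁻¹)

The flasks give 1.61 × 10⁻⁴ M, 5.87 × 10⁻⁴ M, 0.00382 M, 0.0150 M and 0.00974 M, a row that rises, then falls. Ochre ends with capped ends at 55.1% of its charge, less than the frozen 62.4%. In amber, 94.9% of the second end groups are left at 12.0 h, and raising that to the power S gives 42.6% for the one-sided end groups, which stand at 50.1%.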